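Retrosynthesis: the biaryl C–C bond is cut first, then the para C–allyl bond, the side-chain C–OH bond (alkene hydration), the C2–O–aryl bond (tertiary alkoxide plus aryliodonium salt) and the C2–CH3 bond (ketone via a spiro-epoxide); last, ring A is opened at C1=C8a and C4–C4a.
Enabling feature (decalin numbered C2 = ether carbon, C4a = methyl-bearing fusion carbon, C7 = carbon carrying the CMe2OH branch, C8a = fusion CH): ring B with its C4a methyl and C7 branch is the ring of dihydrocarvone, and C1–C4 of ring A are the four carbons of methyl vinyl ketone.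
Forward: (R)-carvone gives the dihydrocarvone imine; ring A is annulated onto ring B (Michael addition, then aldol condensation); the octalone is reduced to the trans-decalone; C2 is methylenated and reduced to the tertiary alcohol; this is O-arylated, the side chain hydrated, the allyl group attached, and the second aryl ring joined last.
Stereochemistry: C7 comes from (R)-carvone; C4a from the (R)-1-phenylethylamine auxiliary; C8a from axial protonation in the Li/NH3 reduction (trans fusion); C2 from the thermodynamically controlled sulfoxonium-ylide epoxidation (equatorial CH2, axial O) followed by hydride opening.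

Key step: step 3

Remark: dihydrocarvone is carried as its C2-epimer mixture (the SMILES show the major trans isomer), because C2 becomes sp2 in the enamine of step 3. The target is a trans-decalin with the aryloxy group axial and the C2 methyl equatorial.

Step 1
Reactants: 1 (R)-carvone
Product: 2 (2R,5R)-2-methyl-5-(prop-1-en-2-yl)cyclohexan-1-one (dihydrocarvone, with its 2S epimer)
Conditions: LiBH(s-Bu)3, THF, −78 °C; then H2O
Reagents that add atoms: none
Why: Conjugate (1,4) hydride reduction of the enone by the bulky trialkylborohydride should leave the isolated isopropenyl alkene and the C5 stereocentre untouched; the new C2 centre may form as an epimer mixture because it is erased in step 3.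

Step 2
Reactants: 2 dihydrocarvone; 3 (R)-1-phenylethylamine
Product: 4 (5R)-2-methyl-N-[(1R)-1-phenylethyl]-5-(prop-1-en-2-yl)cyclohexan-1-imine
Conditions: TsOH·H2O (cat.), toluene, reflux, Dean–Stark trap
Reagents that add atoms: none
Why: Acid-catalysed imine condensation driven by azeotropic removal of water; neither the C5 centre nor the amine stereocentre is enolisable, and C2 epimerises through the enamine without consequence.

Step 3
Reactants: 4 dihydrocarvone (R)-1-phenylethylimine; 5 methyl vinyl ketone
Product: 9 (4aS,7R)-4a-methyl-7-(prop-1-en-2-yl)-4,4a,5,6,7,8-hexahydronaphthalen-2(3H)-one, via Michael adduct imine 6 (not isolated), via diketone 7 (not isolated), via aldol ketol 8 (not isolated)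
Conditions: 5 (1.3 equiv), THF, 40 °C; then 10% aq AcOH, rt; then NaOMe, MeOH, 60 °C
Reagents that add atoms: none
Why: The imine equilibrates with its secondary enamines, and only the tetrasubstituted tautomer (C=C towards the methyl-bearing carbon) reacts: its N–H lies syn to the nucleophilic carbon, so C–C bond formation to the β-carbon of methyl vinyl ketone and transfer of the N–H proton to the α-carbon occur together in a compact six-membered aza-ene-type transition state, which forms C4–C4a and regenerates an imine (6). The closest known reaction type is the chiral-imine (secondary-enamine) Michael addition followed by Robinson annulation. Mild acid hydrolysis should free diketone 7 and the auxiliary, and methoxide then closes ring A by a 6-(enolendo)-exo-trig aldol addition of the methyl-ketone enolate carbon (C1) to the C8a carbonyl, giving ketol 8, which loses water by E1cB elimination to the conjugated C1=C8a enone. The one new stereocentre, C4a, is set by the (R)-1-phenylethyl group: with its C–H bond eclipsing the enamine plane the phenyl ring covers one face and the enone approaches from the other, the sense known for this auxiliary with 2-methylcyclohexanone, which here places the methyl cis to the C7 branch; C7 is carried over unchanged from carvone. The step needs C4a-versus-C8 regioselectivity, secured by the requirement for the more substituted enamine and internal proton transfer, and facial selectivity against the ring's own preference for a chain syn to the equatorial C7 branch, secured by running the addition without base or protic acid so that only the auxiliary-bound enamine, never a free enolate, can react.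

Step 4
Reactants: 9 octalone
Product: 10 (4aS,7R,8aS)-4a-methyl-7-(prop-1-en-2-yl)octahydronaphthalen-2(1H)-one (trans-fused)
Conditions: Li, NH3(l)/THF, t-BuOH (1 equiv), −78 °C; then NH4Cl
Reagents that add atoms: none
Why: Dissolving-metal (Birch-type) reduction of the enone: the β-carbon C8a is protonated axially, anti to the C4a methyl, which should give the trans-fused decalone as a lithium enolate that resists further reduction, and the isolated alkene is inert.

Step 5
Reactants: 10 trans-decalone
Product: 11 (2'R,4a'S,7'R,8a'S)-4a'-methyl-7'-(prop-1-en-2-yl)octahydro-1'H-spiro[oxirane-2,2'-naphthalene] (oxirane O axial, CH2 equatorial)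
Conditions: Me3S(O)I, NaH, DMSO, rt; then 10, 50 °C
Reagents that add atoms: trimethylsulfoxonium iodide, C[S+](C)(C)=O.[I-]
Why: Corey–Chaykovsky epoxidation with the stabilised sulfoxonium ylide: betaine formation is reversible, so the new C–C bond at C2 should end up equatorial and the oxirane oxygen axial (on the face of the C8a hydrogen), the sense known for this reagent with conformationally fixed cyclohexanones such as 3-keto-5α-steroids.

Step 6
Reactants: 11 spiro-epoxide
Product: 12 (2R,4aS,7R,8aS)-2,4a-dimethyl-7-(prop-1-en-2-yl)decahydronaphthalen-2-ol (OH axial)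
Conditions: LiAlH4, THF, 0 °C to rt; aqueous work-up
Reagents that add atoms: none
Why: Hydride opening of the epoxide by SN2 attack at its unhindered CH2 turns that carbon into the equatorial C2 methyl and leaves the axial C2–O bond, and so the C2 configuration, untouched.

Step 7
Reactants: 13 4-bromo-2-chloro-1-iodobenzene
Product: 15 (4-bromo-2-chlorophenyl)(2,4,6-trimethoxyphenyl)iodonium tosylate, via Koser-type iodane 14 (not isolated)
Conditions: mCPBA, TsOH·H2O, MeCN, 77 °C; then 1,3,5-trimethoxybenzene; precipitation with Et2O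
Reagents that add atoms: p-toluenesulfonic acid, Cc1ccc(cc1)S(=O)(=O)O; 1,3,5-trimethoxybenzene, COc1cc(OC)cc(OC)c1
Why: One-pot diaryliodonium synthesis: mCPBA and TsOH oxidise the aryl iodide to a Koser-type hydroxy(tosyloxy)iodane of trivalent iodine, which arylates the electron-rich trimethoxybenzene by electrophilic aromatic substitution; the C–Br and C–Cl bonds are inert to the peracid.

Step 8
Reactants: 12 tertiary alcohol; 15 iodonium tosylate
Product: 16 (2R,4aS,7R,8aS)-2-(4-bromo-2-chlorophenoxy)-2,4a-dimethyl-7-(prop-1-en-2-yl)decahydronaphthalene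
Conditions: NaH, toluene, 40 °C; then 15, rt
Reagents that add atoms: none
Why: Metal-free O-arylation of a tertiary alkoxide with a diaryliodonium salt (ligand exchange at trivalent iodine, then ligand coupling): the electron-poor, ortho-substituted aryl group should be transferred in preference to the electron-rich trimethoxyphenyl dummy, and since the C2–O bond is never broken the C2 configuration is retained.

Step 9
Reactants: 16 aryl ether
Product: 17 (2R,4aS,7R,8aS)-2-(4-bromo-2-chlorophenoxy)-7-(2-hydroxypropan-2-yl)-2,4a-dimethyldecahydronaphthalene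
Conditions: Co(acac)2 (cat.), PhSiH3, O2 (1 atm), THF, rt
Reagents that add atoms: dioxygen, O=O
Why: Mukaiyama hydration (hydrogen-atom transfer from a cobalt hydride to the 1,1-disubstituted alkene, trapping of the tertiary radical by O2, reduction of the peroxide by the silane) should give the Markovnikov tertiary alcohol without touching the aryl halides or the ether, and C7 is not affected.

Step 10
Reactants: 17 bromo chloro aryl ether
Product: 18 (2R,4aS,7R,8aS)-2-(4-allyl-2-chlorophenoxy)-7-(2-hydroxypropan-2-yl)-2,4a-dimethyldecahydronaphthalene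
Conditions: allylBpin, Pd(PPh3)4 (cat.), CsF, THF, 70 °C
Reagents that add atoms: allylboronic acid pinacol ester, C=CCB1OC(C)(C)C(C)(C)O1
Why: Suzuki–Miyaura allylation: zerovalent palladium with PPh3 ligands inserts into the C–Br bond but not into the stronger, more hindered C–Cl bond, and the fluoride-activated allylboronate then transfers its allyl group.

Step 11
Reactants: 19 4-bromophenol
Product: 20 1-(allyloxy)-4-bromobenzene
Conditions: allyl bromide, K2CO3, acetone, reflux
Reagents that add atoms: allyl bromide, C=CCBr
Why: Williamson ether synthesis (SN2 of the phenoxide on allyl bromide).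

Step 12
Reactants: 20 allyl 4-bromophenyl ether
Product: 21 2-allyl-4-bromophenol
Conditions: N,N-diethylaniline, 200 °C
Reagents that add atoms: none
Why: Aromatic Claisen rearrangement ([3,3]-sigmatropic shift to the free ortho carbon, then tautomerisation to the phenol).

Step 13
Reactants: 21 2-allyl-4-bromophenol
Product: 22 2-allyl-4-(4,4,5,5-tetramethyl-1,3,2-dioxaborolan-2-yl)phenol
Conditions: B2pin2, Pd(dppf)Cl2 (cat.), KOAc, 1,4-dioxane, 90 °C
Reagents that add atoms: bis(pinacolato)diboron, CC1(C)OB(OC1(C)C)B1OC(C)(C)C(C)(C)O1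
Why: Miyaura borylation of the aryl bromide, a reaction that tolerates free phenols when the weak base KOAc is used.

Step 14
Reactants: 18 aryl chloride; 22 arylboronate
Product: 23 3',5-diallyl-2-{[(2R,4aS,7R,8aS)-7-(2-hydroxypropan-2-yl)-2,4a-dimethyldecahydronaphthalen-2-yl]oxy}-[1,1'-biphenyl]-4'-ol (target)
Conditions: Pd(OAc)2 (cat.), SPhos, K3PO4, toluene/H2O 10:1, 90 °C
Reagents that add atoms: none
Why: Suzuki–Miyaura biaryl coupling: the electron-rich dialkylbiarylphosphine SPhos lets zerovalent palladium insert into the hindered ortho-alkoxy C–Cl bond, phosphate activates the boronate, and the free phenol, the tertiary alcohol, both allyl groups and all four stereocentres are spectators.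

Compound list
1 | (R)-carvone | CC1=CC[C@H](CC1=O)C(C)=C | starting material
2 | (2R,5R)-2-methyl-5-(prop-1-en-2-yl)cyclohexan-1-one (dihydrocarvone, major epimer) | C[C@@H]1CC[C@@H](C(C)=C)CC1=O | intermediate
3 | (R)-1-phenylethylamine | C[C@@H](N)c1ccccc1 | starting material
4 | (5R)-2-methyl-N-[(1R)-1-phenylethyl]-5-(prop-1-en-2-yl)cyclohexan-1-imine | C[C@@H]1CC[C@@H](C(C)=C)CC1=N[C@H](C)c1ccccc1 | intermediate
5 | methyl vinyl ketone | C=CC(C)=O | starting material
6 | (2S,5R)-2-methyl-2-(3-oxobutyl)-N-[(1R)-1-phenylethyl]-5-(prop-1-en-2-yl)cyclohexan-1-imine | CC(=O)CC[C@]1(C)CC[C@@H](C(C)=C)CC1=N[C@H](C)c1ccccc1 | intermediate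
7 | (2S,5R)-2-methyl-2-(3-oxobutyl)-5-(prop-1-en-2-yl)cyclohexan-1-one | CC(=O)CC[C@]1(C)CC[C@@H](C(C)=C)CC1=O | intermediate
8 | (4aS,7R,8aS)-8a-hydroxy-4a-methyl-7-(prop-1-en-2-yl)octahydronaphthalen-2(1H)-one (cis-fused ketol; either C8a epimer dehydrates to 9) | O=C1CC[C@]2(C)CC[C@@H](C(C)=C)C[C@]2(O)C1 | intermediate
9 | (4aS,7R)-4a-methyl-7-(prop-1-en-2-yl)-4,4a,5,6,7,8-hexahydronaphthalen-2(3H)-one | O=C1CC[C@]2(C)CC[C@@H](C(C)=C)CC2=C1 | intermediate
10 | (4aS,7R,8aS)-4a-methyl-7-(prop-1-en-2-yl)octahydronaphthalen-2(1H)-one | O=C1CC[C@]2(C)CC[C@@H](C(C)=C)C[C@H]2C1 | intermediate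
11 | (2'R,4a'S,7'R,8a'S)-4a'-methyl-7'-(prop-1-en-2-yl)octahydro-1'H-spiro[oxirane-2,2'-naphthalene] | C1O[C@@]12CC[C@]3(C)CC[C@@H](C(C)=C)C[C@H]3C2 | intermediate
12 | (2R,4aS,7R,8aS)-2,4a-dimethyl-7-(prop-1-en-2-yl)decahydronaphthalen-2-ol | O[C@]1(C)CC[C@]2(C)CC[C@@H](C(C)=C)C[C@H]2C1 | intermediate
13 | 4-bromo-2-chloro-1-iodobenzene | Clc1cc(Br)ccc1I | starting material
14 | 4-bromo-2-chloro-1-[hydroxy(tosyloxy)iodo]benzene | Cc1ccc(cc1)S(=O)(=O)OI(O)c1ccc(Br)cc1Cl | intermediate
15 | (4-bromo-2-chlorophenyl)(2,4,6-trimethoxyphenyl)iodonium tosylate | COc1cc(OC)c([I+]c2ccc(Br)cc2Cl)c(OC)c1.Cc1ccc(cc1)S(=O)(=O)[O-] | intermediate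
16 | (2R,4aS,7R,8aS)-2-(4-bromo-2-chlorophenoxy)-2,4a-dimethyl-7-(prop-1-en-2-yl)decahydronaphthalene | Clc1cc(Br)ccc1O[C@]1(C)CC[C@]2(C)CC[C@@H](C(C)=C)C[C@H]2C1 | intermediate
17 | (2R,4aS,7R,8aS)-2-(4-bromo-2-chlorophenoxy)-7-(2-hydroxypropan-2-yl)-2,4a-dimethyldecahydronaphthalene | Clc1cc(Br)ccc1O[C@]1(C)CC[C@]2(C)CC[C@@H](C(C)(C)O)C[C@H]2C1 | intermediate
18 | (2R,4aS,7R,8aS)-2-(4-allyl-2-chlorophenoxy)-7-(2-hydroxypropan-2-yl)-2,4a-dimethyldecahydronaphthalene | C=CCc1ccc(O[C@]2(C)CC[C@]3(C)CC[C@@H](C(C)(C)O)C[C@H]3C2)c(Cl)c1 | intermediate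
19 | 4-bromophenol | Oc1ccc(Br)cc1 | starting material
20 | 1-(allyloxy)-4-bromobenzene | C=CCOc1ccc(Br)cc1 | intermediate
21 | 2-allyl-4-bromophenol | Oc1ccc(Br)cc1CC=C | intermediate
22 | 2-allyl-4-(4,4,5,5-tetramethyl-1,3,2-dioxaborolan-2-yl)phenol | Oc1ccc(B2OC(C)(C)C(C)(C)O2)cc1CC=C | intermediate
23 | 3',5-diallyl-2-{[(2R,4aS,7R,8aS)-7-(2-hydroxypropan-2-yl)-2,4a-dimethyldecahydronaphthalen-2-yl]oxy}-[1,1'-biphenyl]-4'-ol | C=CCc1ccc(O[C@]2(C)CC[C@]3(C)CC[C@@H](C(C)(C)O)C[C@H]3C2)c(-c2ccc(O)c(CC=C)c2)c1 | target

Total step count: 14. Longest linear sequence: 10 steps (steps 1–6, 8, 9, 10 and 14); steps 7 and 11–13 make the two aryl partners.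

Steps most likely to fail

1. Step 8. The crowded axial alkoxide may act as a base instead of a nucleophile towards the iodonium salt (ortho-deprotonation to an aryne, or electron transfer), or ligand coupling may deliver the wrong aryl group. The fallback sets out from 12 and returns at 16. Alcohol 12 is deprotonated with KH in THF and the alkoxide displaces fluoride from 2-chloro-1-fluoro-4-nitrobenzene (SNAr para to the nitro group) to give (2R,4aS,7R,8aS)-2-(2-chloro-4-nitrophenoxy)-2,4a-dimethyl-7-(prop-1-en-2-yl)decahydronaphthalene F1. Fe and NH4Cl in aqueous ethanol reduce the nitro group, without touching the aryl chloride or the alkene, to the aniline 3-chloro-4-{[(2R,4aS,7R,8aS)-2,4a-dimethyl-7-(prop-1-en-2-yl)decahydronaphthalen-2-yl]oxy}aniline F2. Non-aqueous Sandmeyer bromination (t-BuONO, CuBr2, MeCN) through the arenediazonium bromide F3 then gives 16.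

2. Step 3. The auxiliary has to force the enone onto the ring face that the equatorial C7 branch disfavours, so the addition may be slow and the facial selectivity at C4a may erode. The fallback sets out from 2 and returns at 9; it turns the ring's own bias around instead of opposing it. HBr in AcOH adds to the isopropenyl group of 2 to give the tertiary bromide (2R,5R)-5-(2-bromopropan-2-yl)-2-methylcyclohexan-1-one F4. KOH in MeOH closes a cyclopropane (the C6 enolate displaces bromide, 3-exo-tet) to 2-carone F5. Base-mediated Robinson annulation of F5 with 5 (KOH, EtOH) can enolise only towards the methyl-bearing carbon, and the gem-dimethylcyclopropane blocks its own face, so the chain should enter anti to it and the methyl end up cis to the future C7 branch, giving the cyclopropane-fused octalone F6. HCl in EtOH opens the conjugated cyclopropane by homoconjugate addition to (4aS,7R)-7-(2-chloropropan-2-yl)-4a-methyl-4,4a,5,6,7,8-hexahydronaphthalen-2(3H)-one F7, and NaOAc in hot AcOH eliminates HCl to the isopropenyl group of 9.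

3. Step 14. Oxidative addition into the crowded, electron-rich C–Cl bond may be slower than protodeboronation of the electron-rich hydroxyphenylboronate, and long heating invites migration of the allyl double bonds into conjugation. The fallback sets out from 18 and returns at 23 with the coupling roles inverted, so that the slow C–Cl activation no longer competes with a fragile partner. Miyaura borylation of 18 (B2pin2, Pd2(dba)3, XPhos, KOAc, 1,4-dioxane, 100 °C) gives the pinacol boronate of 18, (2R,4aS,7R,8aS)-2-[4-allyl-2-(4,4,5,5-tetramethyl-1,3,2-dioxaborolan-2-yl)phenoxy]-7-(2-hydroxypropan-2-yl)-2,4a-dimethyldecahydronaphthalene F8, which is coupled with the more reactive aryl bromide 21 under mild Suzuki–Miyaura conditions (Pd(dppf)Cl2, K2CO3, 1,4-dioxane/H2O, 80 °C).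

Further compounds
F1 | step 8 | (2R,4aS,7R,8aS)-2-(2-chloro-4-nitrophenoxy)-2,4a-dimethyl-7-(prop-1-en-2-yl)decahydronaphthalene | [O-][N+](=O)c1ccc(O[C@]2(C)CC[C@]3(C)CC[C@@H](C(C)=C)C[C@H]3C2)c(Cl)c1
F2 | step 8 | 3-chloro-4-{[(2R,4aS,7R,8aS)-2,4a-dimethyl-7-(prop-1-en-2-yl)decahydronaphthalen-2-yl]oxy}aniline | Nc1ccc(O[C@]2(C)CC[C@]3(C)CC[C@@H](C(C)=C)C[C@H]3C2)c(Cl)c1
F3 | step 8 | arenediazonium bromide of F2 (not isolated) | N#[N+]c1ccc(O[C@]2(C)CC[C@]3(C)CC[C@@H](C(C)=C)C[C@H]3C2)c(Cl)c1.[Br-]
F4 | step 3 | (2R,5R)-5-(2-bromopropan-2-yl)-2-methylcyclohexan-1-one | C[C@@H]1CC[C@@H](C(C)(C)Br)CC1=O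
F5 | step 3 | 2-carone, 3,7,7-trimethylbicyclo[4.1.0]heptan-2-one with the cyclopropane cis-fused on the face of the former branch | C[C@@H]1CC[C@H]2C(C)(C)[C@H]2C1=O
F6 | step 3 | cyclopropane-fused octalone: 9 with its side-chain CMe2 carbon bonded to both C7 and C8, on the face of the C4a methyl | O=C1CC[C@]2(C)CC[C@H]3C(C)(C)[C@H]3C2=C1
F7 | step 3 | (4aS,7R)-7-(2-chloropropan-2-yl)-4a-methyl-4,4a,5,6,7,8-hexahydronaphthalen-2(3H)-one | O=C1CC[C@]2(C)CC[C@@H](C(C)(C)Cl)CC2=C1
F8 | step 14 | (2R,4aS,7R,8aS)-2-[4-allyl-2-(4,4,5,5-tetramethyl-1,3,2-dioxaborolan-2-yl)phenoxy]-7-(2-hydroxypropan-2-yl)-2,4a-dimethyldecahydronaphthalene | C=CCc1ccc(O[C@]2(C)CC[C@]3(C)CC[C@@H](C(C)(C)O)C[C@H]3C2)c(B2OC(C)(C)C(C)(C)O2)c1
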